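In a one-step world the rate of making target follows [reagent] to the first power, so charging more reagent raises it by the same factor. These are the flask and the runs before it.

| setting | oak | alder | flask |
|---|---|---|---|
| starting material | 0.050 M | 0.050 M | 0.050 M |
| reagent | 0.35 equiv | 1.4 equiv | 0.700 equiv |
| free catalyst | 0.2 mol% | 0.2 mol% | 0.2 mol% |
| remark | run made earlier | run made earlier |  |

| run | time / min | target / % |
|---|---|---|
| oak | 0.200 | 0 |
| oak | 0.500 | 0.4 |
| oak | 1.00 | 0.7 |
| oak | 1.50 | 1.0 |
| oak | 2.00 | 1.3 |
| oak | 3.00 | 2.0 |
| oak | 4.00 | 2.6 |
| alder | 0.500 | 0.5 |
| alder | 1.00 | 1.1 |
| alder | 1.50 | 1.3 |
| alder | 2.00 | 2.2 |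
| alder | 2.50 | 2.8 |
| alder | 3.00 | 2.6 |
| alder | 4.00 | 3.1 |

(readings scatter by 0.3 percentage points)

- the numbers in the tables scatter with a standard deviation of 0.3 percentage points
- no earlier run changes the charge of free catalyst; that part of a forecast is a guess
- what has left starting material counts as converted, also if it is not yet product

- factor on the rate of making target when 20% of the starting material are converted if reagent is charged twice over
- factor on the rate when 20% of the starting material are converted if free catalyst is charged at 0.02 mol% instead

Alder has 4.00 times the reagent of oak, yet its target readings, summed over the times both runs share, stand at 1.35 times oak's. So the one-step world fails, and I carry one quantity instead: the apparent order in reagent, the logarithm of that target ratio over the logarithm of the charge ratio, 0.216. This is a reading and carries the scatter. Raised to this order, a doubled charge gives my own factor of 1.16. No run varies the free catalyst, so I make no reckoning of my own for it.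

The forecast gives 1.3 for dbl, between 1 and 1.75, which is above my factor, on the view “which suggests approaching saturation”. For ratio it guesses 0.15, between 0.08 and 0.35.

The flask gives 1.11 for dbl and 0.0121 for ratio.

    2 reagent → homo dimer (k = 2.20 /M/s)
    reagent + catalyst intermediate → free catalyst + target (k = 220 /M/s)
    starting material + free catalyst → free catalyst + open intermediate (k = 89.0 /M/s)
    starting material + reagent → uncatalysed product (k = 0.00620 /M/s)
    free catalyst + open intermediate ⇌ catalyst intermediate (K = 7.20 /M, k = 2600 /M/s)

Read back through the same rule, the flask's 1.11 is an order of 0.148, beside my 0.216. The step from reagent to homo dimer holds this order down: the simulated run of this flask without that step has an apparent order of 0.90, against 0.20 with it, and there the rule turns a doubled charge into a factor of 1.87, larger by a factor of 1.61 than what my order of 0.216 gives. The same step raises the apparent order in free catalyst from 1.0 to 1.8.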